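**Retrosynthetic overview**
- Target 10 comes from the (R)-tetrahydroquinoline 9 by a final peracid N-oxidation; the oxygen is put back because the key step uses it up.
- Ring B (carbocycle C4a–C5–C6–C7–C8–C8a) is cut at C5–C6 and at C8–C8a in one stroke, a formal (3+3) disconnection to the (E)-5-alkenylpyridine N-oxide 6 and allyl phosphate 7.
- Enabling feature: in ring A (pyridine) C8a–H is the only unsubstituted carbon; it sits between N+–O− (which makes C8a an acceptor for an alkylcopper and leaves as the internal oxidant) and C4a, which carries the styrene-like C5=C bond. One chiral copper hydride catalyst can therefore set C5 and then deliver C8 to C8a.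
- 6 comes from Suzuki–Miyaura coupling of bromo N-oxide 3 (from 3,4-dimethoxy-2-methylpyridine 1 by bromination and N-oxidation) with (E)-alkenylboronate 5 (from 6-phenyl-1-hexyne 4).
- Ring order: ring A is bought; ring B is the only ring formed (step 5).

Key step: step 5

Assumption: 1, 4 and 7 are taken as purchasable compounds.
Assumption: (R)-DTBM-SEGPHOS is taken to give the (R) centre at C5, by analogy with the sense recalled for hydrocupration of β-alkylstyrenes; if the sense is the opposite, the (S)-ligand is used and nothing else changes.

**Route**

Step 1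
Reactants: 1 3,4-dimethoxy-2-methylpyridine
Product: 2 5-bromo-3,4-dimethoxy-2-methylpyridine
Conditions: NBS (1.05 equiv), MeCN, 0 °C to rt, dark
Reagents that add atoms: N-bromosuccinimide, O=C1CCC(=O)N1Br
Why: Electrophilic aromatic bromination should go to C5 (pyridine numbering), which is ortho to the 4-methoxy group and β to nitrogen, so that its σ-complex is stabilised by the methoxy oxygen without positive charge on nitrogen (unlike attack at C6), while polar conditions in the dark disfavour radical bromination of the 2-methyl group.

Step 2
Reactants: 2 5-bromo-3,4-dimethoxy-2-methylpyridine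
Product: 3 5-bromo-3,4-dimethoxy-2-methylpyridine 1-oxide
Conditions: mCPBA (1.2 equiv), CH2Cl2, 0 °C to rt
Reagents that add atoms: 3-chloroperoxybenzoic acid, OOC(=O)c1cccc(Cl)c1
Why: Peracid N-oxidation of a pyridine, in which the ring nitrogen is the only site the peracid can oxidise; doing it before the alkene is introduced avoids competing epoxidation.

Step 3
Reactants: 4 6-phenyl-1-hexyne
Product: 5 (E)-4,4,5,5-tetramethyl-2-(6-phenylhex-1-en-1-yl)-1,3,2-dioxaborolane
Conditions: HBpin (1.1 equiv), Cp2ZrHCl (10 mol%), Et3N (10 mol%), neat, 60 °C
Reagents that add atoms: pinacolborane, [H]B1OC(C)(C)C(C)(C)O1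
Why: Zirconium-catalysed syn hydroboration of a terminal alkyne places boron on the terminal carbon and should give the (E)-alkenylboronate only.

Step 4
Reactants: 3 5-bromo-3,4-dimethoxy-2-methylpyridine 1-oxide; 5 (E)-4,4,5,5-tetramethyl-2-(6-phenylhex-1-en-1-yl)-1,3,2-dioxaborolane
Product: 6 (E)-3,4-dimethoxy-2-methyl-5-(6-phenylhex-1-en-1-yl)pyridine 1-oxide
Conditions: Pd(dppf)Cl2 (5 mol%), K2CO3 (3 equiv), 1,4-dioxane/H2O, 80 °C
Reagents that add atoms: none
Why: Suzuki–Miyaura coupling, in which oxidative addition of zerovalent palladium into the C–Br bond and transmetallation of the alkenylboronate proceed with retention of the E geometry, and pyridine N-oxides are tolerated.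

Step 5
Reactants: 6 (E)-3,4-dimethoxy-2-methyl-5-(6-phenylhex-1-en-1-yl)pyridine 1-oxide; 7 diethyl allyl phosphate
Product: 9 (R)-3,4-dimethoxy-2-methyl-5-(5-phenylpentyl)-5,6,7,8-tetrahydroquinoline, via homoallyl N-oxide 8 (not isolated)
Conditions: Cu(OAc)2 (5 mol%), (R)-DTBM-SEGPHOS (5.5 mol%), (MeO)2MeSiH (4 equiv), LiOtBu (1.1 equiv), 7 (1.0 equiv), THF, rt until 6 is consumed, then 50 °C
Reagents that add atoms: none
Why: Proposed new method: the ligated copper hydride should add syn across the styrene-like C5=C bond of 6 (copper on benzylic C5) and the C5–Cu bond should be allylated by 7 with retention to give 8 (bond C5–C6); the same catalyst should then hydrocuprate the new terminal alkene in the anti-Markovnikov sense, the primary C8–Cu should add to C8a of the C8a=N+–O− unit (bond C8–C8a), and loss of Cu–OH should rearomatise ring A to 9 while the silane returns Cu–H. The closest known reaction types are the copper hydride-catalysed enantioselective hydroallylation of vinylarenes with allylic phosphates and the copper hydride-catalysed C2-alkylation of quinoline N-oxides with vinylarenes, where the N-oxide is activating group and internal oxidant; new here are their union in one flask, a primary alkylcopper as the nucleophile and a pyridine N-oxide as the acceptor. Ring B closes in the 6-exo-trig mode (C8 onto C8a of the C8a=N bond, nitrogen outside the new ring). The C5 stereocentre is set by the chiral bisphosphine in the hydrocupration, is carried through the stereoretentive allylation and is not touched in the second stage. The step needs the conjugated alkene to react before the unactivated one, which its faster hydrocupration, the room-temperature first stage and 7 as limiting electrophile should secure, and it needs ring attack at C8a only, which is secured because C8a is the sole unsubstituted ring carbon, is next to the copper-binding oxygen and is reached over a six-membered closure, while the other six-membered closure, onto C4, is blocked by its methoxy group.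

Step 6
Reactants: 9 (R)-3,4-dimethoxy-2-methyl-5-(5-phenylpentyl)-5,6,7,8-tetrahydroquinoline
Product: 10 (R)-3,4-dimethoxy-2-methyl-5-(5-phenylpentyl)-5,6,7,8-tetrahydroquinoline 1-oxide
Conditions: mCPBA (1.1 equiv), CH2Cl2, 0 °C to rt
Reagents that add atoms: 3-chloroperoxybenzoic acid, OOC(=O)c1cccc(Cl)c1
Why: Peracid N-oxidation of a 2,6-dialkylpyridine; no alkene is left and the C5–H stereocentre is not involved, so the configuration of 9 should be kept.

**Compound list**
1 | 3,4-dimethoxy-2-methylpyridine | COc1ccnc(C)c1OC | starting material
2 | 5-bromo-3,4-dimethoxy-2-methylpyridine | COc1c(Br)cnc(C)c1OC | intermediate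
3 | 5-bromo-3,4-dimethoxy-2-methylpyridine 1-oxide | COc1c(Br)c[n+]([O-])c(C)c1OC | intermediate
4 | 6-phenyl-1-hexyne | C#CCCCCc1ccccc1 | starting material
5 | (E)-4,4,5,5-tetramethyl-2-(6-phenylhex-1-en-1-yl)-1,3,2-dioxaborolane | CC1(C)OB(/C=C/CCCCc2ccccc2)OC1(C)C | intermediate
6 | (E)-3,4-dimethoxy-2-methyl-5-(6-phenylhex-1-en-1-yl)pyridine 1-oxide | COc1c(/C=C/CCCCc2ccccc2)c[n+]([O-])c(C)c1OC | intermediate
7 | diethyl allyl phosphate | C=CCOP(=O)(OCC)OCC | starting material
8 | (R)-3,4-dimethoxy-2-methyl-5-(9-phenylnon-1-en-4-yl)pyridine 1-oxide | COc1c(OC)c(C)[n+]([O-])cc1[C@H](CCCCCc1ccccc1)CC=C | intermediate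
9 | (R)-3,4-dimethoxy-2-methyl-5-(5-phenylpentyl)-5,6,7,8-tetrahydroquinoline | COc1c(OC)c(C)nc2c1[C@H](CCCCCc1ccccc1)CCC2 | intermediate
10 | (R)-3,4-dimethoxy-2-methyl-5-(5-phenylpentyl)-5,6,7,8-tetrahydroquinoline 1-oxide | COc1c(OC)c(C)[n+]([O-])c2c1[C@H](CCCCCc1ccccc1)CCC2 | target

Total step count: 6. Longest linear sequence: 5 steps (1 → 2 → 3 → 6 → 9 → 10); step 3 makes 5 in a side branch.

**Steps most likely to fail**

1. Step 5 (proposed new method). The sequence may stall after the first C–C bond, because the primary alkylcopper is protonated or the N-oxide is reduced by the silane faster than C8 is delivered to C8a. The fallback sets out from 6 and comes back at 9.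
 - Only the hydroallylation, a known reaction type for vinylarenes, is run at room temperature and stopped when 6 is consumed, and 8 is isolated.
 - MeOTf in CH2Cl2 methylates the N-oxide oxygen to give (R)-1,3,4-trimethoxy-2-methyl-5-(9-phenylnon-1-en-4-yl)pyridin-1-ium trifluoromethanesulfonate F1.
 - Catecholborane with catalytic N,N-dimethylacetamide hydroborates the terminal alkene to the B-alkylcatecholborane (S)-5-[1-(1,3,2-benzodioxaborol-2-yl)-9-phenylnonan-4-yl]-1,3,4-trimethoxy-2-methylpyridin-1-ium trifluoromethanesulfonate F2, which is not isolated. The descriptor changes only because boron ranks below carbon; the spatial arrangement is that of 8.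
 - Di-tert-butyl hyponitrite and 2,4,6-collidine then start the known radical chain alkylation of N-methoxypyridinium salts by alkylcatecholboranes: the primary C8 radical closes onto C8a (Minisci-type, six-membered), and the adduct loses a proton and a methoxyl radical, which carries the chain at boron, to give 9.

2. Step 1. Site selectivity between the two ring C–H positions may be poor, or radical bromination of the 2-methyl group may compete. The fallback sets out from 1 and comes back at 2.
 - The 4-methoxy group, para to nitrogen, is cleaved selectively with NaSEt in DMF at 100 °C to give 3-methoxy-2-methylpyridin-4(1H)-one F3.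
 - NBS in DMF brominates F3 at C5, the nucleophilic α-carbon of its vinylogous amide, to give 5-bromo-3-methoxy-2-methylpyridin-4(1H)-one F4.
 - POCl3 at 90 °C converts F4 into 5-bromo-4-chloro-3-methoxy-2-methylpyridine F5.
 - NaOMe in MeOH at reflux displaces the activated 4-chloride, not the 5-bromide, to give 2.

3. Step 4. The N-oxide oxygen may be lost to the phosphine/palladium system, or oxidative addition at the electron-rich bromide flanked by a methoxy group may be slow enough for protodeboronation of 5 to take over. The fallback sets out from 2 and comes back at 6.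
 - The order of coupling and oxidation is reversed: 2 and 5 are joined under the same Suzuki–Miyaura conditions to give (E)-3,4-dimethoxy-2-methyl-5-(6-phenylhex-1-en-1-yl)pyridine F6.
 - The ring nitrogen, more nucleophilic toward a peracid than the 1,2-disubstituted alkene, is then oxidised with one equivalent of mCPBA in CH2Cl2 at −10 °C to give 6.

Further compounds
F1 | step 5 | (R)-1,3,4-trimethoxy-2-methyl-5-(9-phenylnon-1-en-4-yl)pyridin-1-ium trifluoromethanesulfonate | COc1c(OC)c(C)[n+](OC)cc1[C@H](CCCCCc1ccccc1)CC=C.[O-]S(=O)(=O)C(F)(F)F
F2 | step 5 | (S)-5-[1-(1,3,2-benzodioxaborol-2-yl)-9-phenylnonan-4-yl]-1,3,4-trimethoxy-2-methylpyridin-1-ium trifluoromethanesulfonate | COc1c(OC)c(C)[n+](OC)cc1[C@H](CCCCCc1ccccc1)CCCB1Oc2ccccc2O1.[O-]S(=O)(=O)C(F)(F)F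
F3 | step 1 | 3-methoxy-2-methylpyridin-4(1H)-one | Cc1[nH]ccc(=O)c1OC
F4 | step 1 | 5-bromo-3-methoxy-2-methylpyridin-4(1H)-one | Cc1[nH]cc(Br)c(=O)c1OC
F5 | step 1 | 5-bromo-4-chloro-3-methoxy-2-methylpyridine | COc1c(C)ncc(Br)c1Cl
F6 | step 4 | (E)-3,4-dimethoxy-2-methyl-5-(6-phenylhex-1-en-1-yl)pyridine | COc1c(/C=C/CCCCc2ccccc2)cnc(C)c1OC
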